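Red, amber and blue each stand for 4.0 min, so they share their time and part by their equivalents of nucleophile.

all flasks: electrophile 0.020 M

| run | nucleophile | remark | time |
|---|---|---|---|
| delta | 0.92 equiv | run made earlier |  |
| theta | 1.4 equiv | run made earlier |  |
| eta | 2 equiv | run made earlier |  |
| red | 1.00 equiv |  | 4.0 min |
| amber | 1.30 equiv |  | 4.0 min |
| blue | 1.70 equiv |  | 4.0 min |

| run | time / min | electrophile / % | target / % |
|---|---|---|---|
| delta | 0.333 | 79.6 | 21.0 |
| delta | 1.00 | 62.1 | 35.4 |
| delta | 2.00 | 54.4 | 40.9 |
| delta | 3.00 | 50.4 | 40.7 |
| theta | 0.667 | 55.5 | 43.0 |
| theta | 1.33 | 41.5 | 54.1 |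
| theta | 2.00 | 34.4 | 59.0 |
| theta | 3.00 | 29.6 | 62.3 |
| eta | 0.333 | 60.0 | 40.6 |
| eta | 1.00 | 32.0 | 66.3 |
| eta | 2.00 | 17.9 | 76.8 |
| eta | 3.00 | 12.9 | 80.9 |

(standard deviation of a reading: 0.5 percentage points)

- part of the electrophile that has reacted at the end, red
- part of the electrophile that has reacted at the end, amber
- part of the electrophile that has reacted at the end, blue
- what raising the equivalents of nucleophile from its lowest to its highest value here does to the part of the electrophile that has reacted (changes below 5 percentage points count as none) (it rises / no change / it falls)

- the earlier runs were read with a standard deviation of 0.5 percentage points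

1. Main step alone. I began with electrophile and nucleophile reacting one for one. The first eta reading gave a pace of 0.767 min⁻¹ per equivalent of nucleophile. On that pace, red would reach 75.4% by the end.

2. Nucleophile spent twice over. In the last minute of the delta run the electrophile's pace was 0.0764 min⁻¹, while its starting pace was ten times that. The late pace needs 0.0996 of nucleophile per electrophile charged, yet one-for-one spending leaves 0.424. So nucleophile was disappearing faster than electrophile. I named the nucleophile cost, the nucleophile charged per electrophile reacted once a run stalls, and read it from the theta run as 1.99. Dividing the equivalents by the cost gives an estimated stopping point, which I called the ceiling: red 50.3%, amber 65.4%, blue 85.5%. Even blue's ceiling stands below the whole charge, so I treated nucleophile as the limiting reagent.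

3. The rest. The delta readings close 8.9 points short of the charge, so some electrophile goes elsewhere than target, and that run stands 3.3 points past its ceiling. I added this to each ceiling, giving red 53.6%, amber 68.7% and blue 88.8%.

4. The forecast, reckoned otherwise than mine, gave red 56%, amber 69% and blue 83%, and on raising the equivalents it rises, with the words “Conversion clearly rises with equivalents”.

5. The flasks gave red 55.2%, amber 68.7% and blue 83.6%: it rises, by 28 points.

    electrophile + nucleophile ⇌ acid set free + target (K = 0.870, k = 0.870 M⁻¹ s⁻¹)
    nucleophile + acid set free ⇌ protonated nucleophile, settled at all times (K = 46000 M⁻¹)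
    electrophile + target → side product (k = 0.0560 M⁻¹ s⁻¹)
    electrophile → decomposition product (k = 1.90 × 10⁻⁵ s⁻¹)

6. Each target sets acid free, and in the scheme acid binds nucleophile as protonated nucleophile, 0.0124 M in amber at 4.00 min. Amber's cost came out at 1.89. A neighbour of amber charged with 0.330 equiv of nucleophile has a ceiling of 16.6% at the theta cost. It reached 20.6%, a cost of 1.60. At 4.00 min that neighbour held 14.3% target and 79.4% electrophile, with 2.17% of its nucleophile still free.

(The earlier runs and the new flask come from a simulation with made-up constants; noise was put on by code.)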